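**Retrosynthetic overview**

1. Rings: none is built. Rings A, C and B come intact as genistein (1), carried as its 7,4′-bis-MOM ether (2) and, after 5-OH-directed iodination, as the C6 iodide (3).
2. C5 side-chain unit: 3-methylbut-3-en-2-one (4) → lithium dienolate (5) → silyl dienol ether (6).
3. Key C6–CH2 disconnection: Pd-catalysed arylation of 6 by 3, through tin dienolate (7), to the aryl-methyl isopropenyl ketone (8). This is the new step.
4. Stereocenter disconnection: C=O of 8 → (S)-carbinol by oxazaborolidine-catalysed (CBS) reduction, through alkoxyborane (9), to alcohol (10).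
5. Last disconnection: the two MOM ethers of 10 → target (11).

Assumption: genistein, an achiral isoflavone sold in bulk, counts as a commercially available starting material, so the isoflavone core is bought and not rebuilt.

The target stereocenter is (S): OH > isopropenyl > CH2Ar > H.

**Route**

Step 1
Reactants: 1 genistein (5,7-dihydroxy-3-(4-hydroxyphenyl)-4H-chromen-4-one)
Product: 2 5-hydroxy-7-(methoxymethoxy)-3-[4-(methoxymethoxy)phenyl]-4H-chromen-4-one
Conditions: MOMCl (2.3 equiv), K2CO3, acetone, 0 °C to rt
Reagents that add atoms: chloromethyl methyl ether, COCCl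
Why: Base-mediated O-alkylation (MOM ether formation): the acidic 7- and 4′-phenols react, while the 5-OH stays free because it is held in a strong hydrogen bond to the C4 carbonyl.

Step 2
Reactants: 2 5-hydroxy-7-(methoxymethoxy)-3-[4-(methoxymethoxy)phenyl]-4H-chromen-4-one
Product: 3 5-hydroxy-6-iodo-7-(methoxymethoxy)-3-[4-(methoxymethoxy)phenyl]-4H-chromen-4-one
Conditions: BnMe3N·ICl2 (1.1 equiv), CaCO3, CH2Cl2–MeOH (5:2), rt, dark
Reagents that add atoms: benzyltrimethylammonium dichloroiodate, C[N+](C)(C)Cc1ccccc1.Cl[I-]Cl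
Why: Electrophilic aromatic iodination: with O7 capped as an ether, the free hydrogen-bonded 5-OH directs iodine to its only open ortho carbon, C6, rather than C8, and the aryl ether of ring B is not activated enough to react with this mild iodine source.

Step 3
Reactants: 4 3-methylbut-3-en-2-one
Product: 6 trimethyl[(3-methylbuta-1,3-dien-2-yl)oxy]silane, via lithium dienolate 5 (not isolated)
Conditions: LiN(i-Pr)2 (1.05 equiv), THF, −78 °C; then Me3SiCl, −78 °C to rt; distil
Reagents that add atoms: chlorotrimethylsilane, C[Si](C)(C)Cl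
Why: Kinetic enolisation and O-silylation (silyl enol ether formation): the acetyl CH3 is the only position whose deprotonation gives an enolate, so the cross-conjugated 2-siloxydiene is the single product.

Step 4
Reactants: 3 5-hydroxy-6-iodo-7-(methoxymethoxy)-3-[4-(methoxymethoxy)phenyl]-4H-chromen-4-one; 6 trimethyl[(3-methylbuta-1,3-dien-2-yl)oxy]silane
Product: 8 5-hydroxy-7-(methoxymethoxy)-3-[4-(methoxymethoxy)phenyl]-6-(3-methyl-2-oxobut-3-en-1-yl)-4H-chromen-4-one, via tin dienolate 7 (not isolated)
Conditions: Pd(OAc)2 (5 mol%), P(t-Bu)3 (10 mol%), Bu3SnF (2.5 equiv), 6 (2.5 equiv), toluene, 80 °C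
Reagents that add atoms: none
Why: Proposed new method: Pd-catalysed α′-arylation of a cross-conjugated 2-siloxy-1,3-diene with a hindered ortho-hydroxy aryl iodide — Bu3SnF converts 6 into tin dienolate 7, zerovalent palladium inserts into the C6–I bond, tin-to-palladium transmetalation gives an aryl palladium enolate whose only nucleophilic carbon is the CH2 terminus, and reductive elimination forges the C6–CH2 bond with the isopropenyl ketone intact (the excess of 6 and Bu3SnF covers protonolysis by the 5-OH); the closest known reaction type is the Pd-catalysed arylation of silyl enol ethers of simple methyl ketones with tin fluoride (Kuwajima–Urabe and Hartwig α-arylation), which to my knowledge has not been shown for siloxydienes or for free ortho-hydroxy aryl iodides.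

Step 5
Reactants: 8 5-hydroxy-7-(methoxymethoxy)-3-[4-(methoxymethoxy)phenyl]-6-(3-methyl-2-oxobut-3-en-1-yl)-4H-chromen-4-one
Product: 10 5-hydroxy-6-[(2S)-2-hydroxy-3-methylbut-3-en-1-yl]-7-(methoxymethoxy)-3-[4-(methoxymethoxy)phenyl]-4H-chromen-4-one, via alkoxyborane 9 (not isolated)
Conditions: (R)-2-methyl-CBS-oxazaborolidine (20 mol%), catecholborane (2.0 equiv), toluene–CH2Cl2, −78 °C; then MeOH, pH 7 buffer
Reagents that add atoms: none
Why: Corey–Bakshi–Shibata reduction (oxazaborolidine-catalysed, boron only, no metal): the ketone binds the (R)-catalyst·catecholborane complex with the branched sp2 isopropenyl group as the large substituent and the CH2Ar group as the small one, so hydride goes to the face that gives the (S)-carbinol (the same sense in which the (R)-catalyst gives (S)-allylic alcohols from alkenyl alkyl ketones), and at −78 °C catecholborane neither hydroborates the alkene nor reduces the hydrogen-bonded vinylogous-ester carbonyl of ring C.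

Step 6
Reactants: 10 5-hydroxy-6-[(2S)-2-hydroxy-3-methylbut-3-en-1-yl]-7-(methoxymethoxy)-3-[4-(methoxymethoxy)phenyl]-4H-chromen-4-one
Product: 11 5,7-dihydroxy-6-[(2S)-2-hydroxy-3-methylbut-3-en-1-yl]-3-(4-hydroxyphenyl)-4H-chromen-4-one
Conditions: HCl (1.25 M in MeOH), THF, 40 °C
Reagents that add atoms: none
Why: Acid-catalysed acetal exchange (MOM ether methanolysis): the aryl MOM acetals ionise far faster than the inductively deactivated 1,1-disubstituted alkene is protonated, and no bond at the carbinol carbon is broken, so the (S) configuration is kept.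

**Compound list**

1 | genistein, 5,7-dihydroxy-3-(4-hydroxyphenyl)-4H-chromen-4-one | Oc1cc2occ(-c3ccc(O)cc3)c(=O)c2c(O)c1 | starting material
2 | 5-hydroxy-7-(methoxymethoxy)-3-[4-(methoxymethoxy)phenyl]-4H-chromen-4-one | COCOc1cc2occ(-c3ccc(OCOC)cc3)c(=O)c2c(O)c1 | intermediate
3 | 5-hydroxy-6-iodo-7-(methoxymethoxy)-3-[4-(methoxymethoxy)phenyl]-4H-chromen-4-one | COCOc1cc2occ(-c3ccc(OCOC)cc3)c(=O)c2c(O)c1I | intermediate
4 | 3-methylbut-3-en-2-one | CC(=O)C(C)=C | starting material
5 | lithium 3-methylbuta-1,3-dien-2-olate (lithium dienolate, formed in the flask) | [Li]OC(=C)C(C)=C | intermediate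
6 | trimethyl[(3-methylbuta-1,3-dien-2-yl)oxy]silane | C[Si](C)(C)OC(=C)C(C)=C | intermediate
7 | tributyl[(3-methylbuta-1,3-dien-2-yl)oxy]stannane (tin dienolate, formed in the flask) | CCCC[Sn](CCCC)(CCCC)OC(=C)C(C)=C | intermediate
8 | 5-hydroxy-7-(methoxymethoxy)-3-[4-(methoxymethoxy)phenyl]-6-(3-methyl-2-oxobut-3-en-1-yl)-4H-chromen-4-one | C=C(C)C(=O)Cc1c(OCOC)cc2occ(-c3ccc(OCOC)cc3)c(=O)c2c1O | intermediate
9 | catechol borate of 10: the (2S)-carbinol oxygen carries a 1,3,2-benzodioxaborol-2-yl group (alkoxyborane, formed in the flask) | C=C(C)[C@@H](OB1Oc2ccccc2O1)Cc1c(OCOC)cc2occ(-c3ccc(OCOC)cc3)c(=O)c2c1O | intermediate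
10 | 5-hydroxy-6-[(2S)-2-hydroxy-3-methylbut-3-en-1-yl]-7-(methoxymethoxy)-3-[4-(methoxymethoxy)phenyl]-4H-chromen-4-one | C=C(C)[C@@H](O)Cc1c(OCOC)cc2occ(-c3ccc(OCOC)cc3)c(=O)c2c1O | intermediate
11 | 5,7-dihydroxy-6-[(2S)-2-hydroxy-3-methylbut-3-en-1-yl]-3-(4-hydroxyphenyl)-4H-chromen-4-one | C=C(C)[C@@H](O)Cc1c(O)cc2occ(-c3ccc(O)cc3)c(=O)c2c1O | target

**Step count**

Total steps: 6. Longest linear sequence: 5 (steps 1, 2, 4, 5, 6); step 3 is a one-step side branch.

**Three steps most likely to fail**

Step 4 (the new arylation). It can fail in three ways: protodeiodination of 3, Heck-type insertion into the isopropenyl group, or cyclodehydration of the ortho-hydroxybenzyl ketone 8 to a 2-isopropenylbenzofuran. The fallback sets out from iodide 3, uses known chemistry only and comes back at enone 8. Suzuki–Miyaura coupling of 3 with 3-methylbut-2-enylboronic acid pinacol ester (PdCl2(dppf), K3PO4, THF–H2O, 65 °C) gives the 6-prenyl isoflavone F1. A Schenck ene reaction with singlet oxygen (O2, tetraphenylporphyrin, visible light, CH2Cl2, 0 °C) then gives the secondary allylic hydroperoxide F2. Ac2O/pyridine at 0 °C dehydrates it (Kornblum–DeLaMare) to 8. The tertiary hydroperoxide regioisomer cannot dehydrate and is removed by chromatography, so this detour costs yield but not selectivity downstream.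

Step 5 (CBS reduction). The benzyl-type CH2Ar group may not be read as clearly smaller than isopropenyl, and the Lewis-basic pyranone carbonyl may bind the catalyst; either would lower the ee or the rate. The fallback sets out from enone 8 and comes back at alcohol 10. Luche reduction (NaBH4, CeCl3·7H2O, MeOH, −40 °C) gives the racemic allylic alcohol F3. Organocatalytic acylative kinetic resolution follows: benzotetramisole (the antipode found in a test run to acylate the (R)-alcohol), isobutyric anhydride, i-Pr2NEt, CHCl3, 0 °C, to about 55% conversion. The (R)-isobutyrate F4 is separated, and the unreacted (S)-alcohol is 10. The stereocenter is still set by a metal-free catalyst, at the price of at most half the material per pass.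

Step 6 (MOM removal). Methanolic HCl could protonate the isopropenyl group next to two ortho oxygens, leading to chroman or dihydrofuran closure or to methanol addition. The fallback sets out from 10 and comes back at target 11 without protic acid. Me3SiOTf/2,2′-bipyridyl in CH2Cl2 at 0 °C converts the aryl MOM ethers into aryl silyl ethers and silylates the free hydroxyls, giving the tetrakis(trimethylsilyl) ether F5. Aqueous citric acid in MeOH at rt then hydrolyses all four silyl ethers to 11.

**Further compounds**

F1 | step 4 | 5-hydroxy-7-(methoxymethoxy)-3-[4-(methoxymethoxy)phenyl]-6-(3-methylbut-2-en-1-yl)-4H-chromen-4-one | CC(C)=CCc1c(OCOC)cc2occ(-c3ccc(OCOC)cc3)c(=O)c2c1O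
F2 | step 4 | 6-(2-hydroperoxy-3-methylbut-3-en-1-yl)-5-hydroxy-7-(methoxymethoxy)-3-[4-(methoxymethoxy)phenyl]-4H-chromen-4-one (racemic) | C=C(C)C(OO)Cc1c(OCOC)cc2occ(-c3ccc(OCOC)cc3)c(=O)c2c1O
F3 | step 5 | 5-hydroxy-6-(2-hydroxy-3-methylbut-3-en-1-yl)-7-(methoxymethoxy)-3-[4-(methoxymethoxy)phenyl]-4H-chromen-4-one (racemic) | C=C(C)C(O)Cc1c(OCOC)cc2occ(-c3ccc(OCOC)cc3)c(=O)c2c1O
F4 | step 5 | (2R)-1-{5-hydroxy-7-(methoxymethoxy)-3-[4-(methoxymethoxy)phenyl]-4-oxo-4H-chromen-6-yl}-3-methylbut-3-en-2-yl 2-methylpropanoate | C=C(C)[C@H](OC(=O)C(C)C)Cc1c(OCOC)cc2occ(-c3ccc(OCOC)cc3)c(=O)c2c1O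
F5 | step 6 | 6-[(2S)-3-methyl-2-(trimethylsilyloxy)but-3-en-1-yl]-5,7-bis(trimethylsilyloxy)-3-[4-(trimethylsilyloxy)phenyl]-4H-chromen-4-one | C=C(C)[C@@H](O[Si](C)(C)C)Cc1c(O[Si](C)(C)C)cc2occ(-c3ccc(O[Si](C)(C)C)cc3)c(=O)c2c1O[Si](C)(C)C
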